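**Strategy.** The benzoylphloroglucinol ring is disconnected at C5–C6, which unfolds the arene into a benzoyl triketide chain. The feature exploited is that the side-chain oxygen on C2′ lies γ to ring carbon C6 through C1′ and C1, so C6, C1, C1′, C2′ and that oxygen can be held as a γ-lactone. A magnesium-mediated Claisen condensation of the C5 enolate onto this lactone carbonyl then forms the carbocycle, aromatises it and releases the free (R)-carbinol in one operation, without protecting groups. The precursor is a (5R)-3-(3,5-dioxo-5-phenylpentanoyl)oxolan-2-one bearing the 6-methylhepta-1,5-dien-2-yl group on its carbinol carbon, assembled from a resolved vinyl oxirane by one enolate alkylation and two polyanion acylations.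

Key step: step 8

Remark: ring carbons are C1–C6 (C1 side chain, C5 benzoyl) and side-chain carbons C1′–C8′; β-dicarbonyl compounds are drawn as keto forms and are expected as enol and C3-epimer mixtures, which is immaterial because lactone C3 becomes aromatic C1; the (S,S)-(salen)Co(OAc) complex is assumed to spare the (S)-oxirane as it does simple 2-alkyl oxiranes, and the mirror-image complex is used if the sense proves opposite for 7.

Step 1
Reactants: 1 5-bromo-2-methylpent-2-ene; 2 prop-2-yn-1-ol
Product: 5 6-methyl-2-methylidenehept-5-en-1-ol, via (4-methylpent-3-en-1-yl)magnesium bromide 3 (not isolated), via 4-(4-methylpent-3-en-1-yl)-2,5-dihydro-1,2-oxamagnesole 4 (not isolated)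
Conditions: Mg, Et2O, reflux; then 2 (0.4 equiv relative to 1), CuI (10 mol%), Et2O, 0 °C → reflux; cold 1 M HCl
Reagents that add atoms: none
Why: Copper-catalysed carbomagnesiation of a propargylic alkoxide places the homoprenyl group on the internal alkyne carbon and magnesium on the terminal carbon as chelate 4, whose protonolysis should give the 2-substituted allyl alcohol; no stereocentre is formed.

Step 2
Reactants: 5 6-methyl-2-methylidenehept-5-en-1-ol
Product: 6 6-methyl-2-methylidenehept-5-enal
Conditions: MnO2 (activated, 15 equiv), CH2Cl2, 25 °C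
Reagents that add atoms: none
Why: Allylic oxidation with activated MnO2 is selective for the primary allylic alcohol and should leave the isolated trisubstituted alkene untouched; no stereocentre is involved.

Step 3
Reactants: 6 6-methyl-2-methylidenehept-5-enal
Product: 7 rac-2-(6-methylhepta-1,5-dien-2-yl)oxirane
Conditions: Me3S+ I−, n-BuLi, THF, −10 °C; then 6, −78 → 0 °C
Reagents that add atoms: trimethylsulfonium iodide, C[S+](C)C.[I-]
Why: Corey–Chaykovsky epoxidation, in which the unstabilised sulfonium methylide adds to the aldehyde carbonyl in preference to the conjugate position and the betaine closes to the vinyl oxirane, formed as the racemate.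

Step 4
Reactants: 7 rac-2-(6-methylhepta-1,5-dien-2-yl)oxirane
Product: 8 (2S)-2-(6-methylhepta-1,5-dien-2-yl)oxirane
Conditions: (S,S)-(salen)Co(OAc) (1 mol%; salen = N,N′-bis(3,5-di-tert-butylsalicylidene)cyclohexane-1,2-diamine dianion), H2O (0.55 equiv), THF, 0 → 25 °C
Reagents that add atoms: none
Why: Jacobsen hydrolytic kinetic resolution of a terminal oxirane, in which the chiral cobalt salen complex delivers water to the unsubstituted carbon of the (R)-enantiomer only, so that the (S)-oxirane is recovered and the single stereocentre of the target is fixed by catalyst control.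

Step 5
Reactants: 8 (2S)-2-(6-methylhepta-1,5-dien-2-yl)oxirane; 9 ethyl 3-oxobutanoate
Product: 11 (5R)-3-acetyl-5-(6-methylhepta-1,5-dien-2-yl)oxolan-2-one, via ethyl (4R)-2-acetyl-4-hydroxy-9-methyl-5-methylidenedec-8-enoate 10 (not isolated)
Conditions: NaOEt (1.1 equiv), EtOH, 0 → 50 °C; then AcOH
Reagents that add atoms: none
Why: Acetoacetic ester alkylation by an oxirane followed by lactonisation (the classical α-acetyl-γ-butyrolactone synthesis): the enolate should open the unsubstituted oxirane carbon by SN2, the alkoxide of 10 closes onto the ester, and the untouched C–O centre becomes lactone C5 with R configuration, while C3 forms unselectively and is destroyed later.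

Step 6
Reactants: 11 (5R)-3-acetyl-5-(6-methylhepta-1,5-dien-2-yl)oxolan-2-one; 12 N-methoxy-N-methylacetamide
Product: 14 (5R)-5-(6-methylhepta-1,5-dien-2-yl)-3-(3-oxobutanoyl)oxolan-2-one, via tetrahedral hemiaminal adduct 13 (not isolated)
Conditions: LiN(iPr)2 (2.2 equiv), THF, −78 → −20 °C; then 12, −78 → 0 °C; cold 0.5 M HCl to pH 4
Reagents that add atoms: none
Why: Terminal (γ) acylation of a β-keto ester dianion with a Weinreb amide, in which the more reactive methyl carbanion of doubly deprotonated 11 adds to the amide and adduct 13 withholds the new ketone until work-up; no stereocentre is set.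

Step 7
Reactants: 14 (5R)-5-(6-methylhepta-1,5-dien-2-yl)-3-(3-oxobutanoyl)oxolan-2-one; 15 N-methoxy-N-methylbenzamide
Product: 17 (5R)-3-(3,5-dioxo-5-phenylpentanoyl)-5-(6-methylhepta-1,5-dien-2-yl)oxolan-2-one, via tetrahedral hemiaminal adduct 16 (not isolated)
Conditions: LiN(iPr)2 (3.3 equiv), THF, −78 → 0 °C; then 15, −40 → 0 °C; cold 0.5 M HCl to pH 4; used at once without heating
Reagents that add atoms: none
Why: Terminal acylation of a 1,3,5-tricarbonyl trianion (Weinreb ketone synthesis), in which the last-formed methyl carbanion of triply deprotonated 14 attacks the amide and adduct 16 releases the benzoyl ketone only on cold acidic work-up, so the tetracarbonyl chain is never exposed to strong base; no stereocentre is set.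

Step 8
Reactants: 17 (5R)-3-(3,5-dioxo-5-phenylpentanoyl)-5-(6-methylhepta-1,5-dien-2-yl)oxolan-2-one
Product: 19 {2,4,6-trihydroxy-3-[(2R)-2-hydroxy-7-methyl-3-methylideneoct-6-en-1-yl]phenyl}(phenyl)methanone, via bicyclic hemiketal 18 (not isolated)
Conditions: Mg(OMe)2 (4 equiv), MeOH, 25 → 50 °C, argon; then cold 0.5 M HCl to pH 4
Reagents that add atoms: none
Why: Mg(OMe)2 forms the chelated polyenolate of 17, and the enolate carbon C5, flanked by the C4 ketone and the benzoyl carbonyl, adds to the lactone carbonyl C6 in a 6-exo-trig acyl substitution to give hemiketal 18, which collapses by C6–O cleavage so that the ring oxygen leaves as the C2′ alkoxide and the resulting cyclohexanetrione enolises to the phloroglucinol. The closest known reaction type is the Mg(OMe)2-mediated Claisen cyclisation of 3,5,7-trioxoalkanoates and of 6-(acylmethyl)-4-hydroxy-2-pyrones to acylphloroglucinols, here with a γ-lactone as the ester. No stereocentre is formed, and the C2′ centre fixed in step 4 is carried through because only the acyl–oxygen bond is broken. The step needs Claisen rather than aldol folding, which the alkyl substituent on the lactone α-carbon C1 secures: attack of C1 on the benzoyl carbonyl would create a quaternary spiro carbon that cannot aromatise and so reverts, whereas the Claisen product is drained by aromatisation. It also needs C- rather than O-acylation, which magnesium chelation favours; the O-acylation product (pyrone F1) and the methanolysed open-chain methyl ester should both converge on 19 under the same base. Acidification is kept mild and cold so that no phenol adds to the 1,1-disubstituted alkene.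

**Compound list**

1 | 5-bromo-2-methylpent-2-ene | CC(C)=CCCBr | starting material
2 | prop-2-yn-1-ol | C#CCO | starting material
3 | (4-methylpent-3-en-1-yl)magnesium bromide | CC(C)=CCC[Mg]Br | intermediate
4 | 4-(4-methylpent-3-en-1-yl)-2,5-dihydro-1,2-oxamagnesole | CC(C)=CCCC1=C[Mg]OC1 | intermediate
5 | 6-methyl-2-methylidenehept-5-en-1-ol | C=C(CO)CCC=C(C)C | intermediate
6 | 6-methyl-2-methylidenehept-5-enal | C=C(C=O)CCC=C(C)C | intermediate
7 | rac-2-(6-methylhepta-1,5-dien-2-yl)oxirane | C=C(CCC=C(C)C)C1CO1 | intermediate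
8 | (2S)-2-(6-methylhepta-1,5-dien-2-yl)oxirane | C=C(CCC=C(C)C)[C@H]1CO1 | intermediate
9 | ethyl 3-oxobutanoate | CCOC(=O)CC(C)=O | starting material
10 | ethyl (4R)-2-acetyl-4-hydroxy-9-methyl-5-methylidenedec-8-enoate | C=C(CCC=C(C)C)[C@H](O)CC(C(C)=O)C(=O)OCC | intermediate
11 | (5R)-3-acetyl-5-(6-methylhepta-1,5-dien-2-yl)oxolan-2-one | C=C(CCC=C(C)C)[C@H]1CC(C(C)=O)C(=O)O1 | intermediate
12 | N-methoxy-N-methylacetamide | CON(C)C(C)=O | starting material
13 | (5R)-3-{3-hydroxy-3-[methoxy(methyl)amino]butanoyl}-5-(6-methylhepta-1,5-dien-2-yl)oxolan-2-one | C=C(CCC=C(C)C)[C@H]1CC(C(=O)CC(C)(O)N(C)OC)C(=O)O1 | intermediate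
14 | (5R)-5-(6-methylhepta-1,5-dien-2-yl)-3-(3-oxobutanoyl)oxolan-2-one | C=C(CCC=C(C)C)[C@H]1CC(C(=O)CC(C)=O)C(=O)O1 | intermediate
15 | N-methoxy-N-methylbenzamide | CON(C)C(=O)c1ccccc1 | starting material
16 | (5R)-3-{5-hydroxy-5-[methoxy(methyl)amino]-3-oxo-5-phenylpentanoyl}-5-(6-methylhepta-1,5-dien-2-yl)oxolan-2-one | C=C(CCC=C(C)C)[C@H]1CC(C(=O)CC(=O)CC(O)(c2ccccc2)N(C)OC)C(=O)O1 | intermediate
17 | (5R)-3-(3,5-dioxo-5-phenylpentanoyl)-5-(6-methylhepta-1,5-dien-2-yl)oxolan-2-one | C=C(CCC=C(C)C)[C@H]1CC(C(=O)CC(=O)CC(=O)c2ccccc2)C(=O)O1 | intermediate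
18 | (2R)-7-benzoyl-7a-hydroxy-2-(6-methylhepta-1,5-dien-2-yl)hexahydro-1-benzofuran-4,6(2H,5H)-dione | C=C(CCC=C(C)C)[C@H]1CC2C(=O)CC(=O)C(C(=O)c3ccccc3)C2(O)O1 | intermediate
19 | {2,4,6-trihydroxy-3-[(2R)-2-hydroxy-7-methyl-3-methylideneoct-6-en-1-yl]phenyl}(phenyl)methanone | C=C(CCC=C(C)C)[C@H](O)Cc1c(O)cc(O)c(C(=O)c2ccccc2)c1O | target

Total step count: 8. Longest linear sequence: 8 steps (1 and 2 to 19).

**Steps most likely to fail**

First, step 8. The C5 enolate may close too slowly onto the saturated lactone carbonyl, so that methoxide cleaves the β-keto lactone by retro-Claisen loss of the acyl chain before the ring forms. The fallback sets out from 17. DBU in toluene at 50 °C should transfer the acyl group from the C2′ oxygen to the C4 enol oxygen and give 4-hydroxy-3-[(2R)-2-hydroxy-7-methyl-3-methylideneoct-6-en-1-yl]-6-(2-oxo-2-phenylethyl)-2H-pyran-2-one F1, as known for the base-induced cyclisation of 3,5-dioxo esters to 4-hydroxy-2-pyrones. 6-(Acylmethyl)-4-hydroxy-2-pyrones are established substrates for the rearrangement to acylphloroglucinols in methanolic Mg(OMe)2, so F1 under those conditions comes back to the route at 19.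

Second, step 7. Incomplete third deprotonation may lead to acylation at an internal carbon or on oxygen, and the excess amide base may degrade 14 before it reacts. The fallback sets out from 11 and avoids both 14 and the trianion. Ethyl (2-phenyl-1,3-dioxolan-2-yl)acetate F2 is made beforehand from ethyl 3-oxo-3-phenylpropanoate and ethane-1,2-diol (TsOH, toluene, azeotropic water removal). Doubly deprotonated 11 (LiN(iPr)2, 3.2 equiv, THF, −78 → 0 °C) is acylated at its methyl carbon with F2 to give (5R)-5-(6-methylhepta-1,5-dien-2-yl)-3-[3-oxo-4-(2-phenyl-1,3-dioxolan-2-yl)butanoyl]oxolan-2-one F3. Mild ketal hydrolysis (pyridinium p-toluenesulfonate, wet acetone, 40 °C) then frees the benzoyl ketone and comes back to the route at 17.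

Third, step 5. The enolate may attack the allylic oxirane carbon in competition with the unsubstituted one, and ethoxide may deacetylate the product. The fallback sets out from 7 and fixes the site of C–C bond formation with a primary sulfonate:
- Resolution of 7 with the mirror-image (R,R)-(salen)Co(OAc) complex and H2O (0.45 equiv) should give (2S)-7-methyl-3-methylideneoct-6-ene-1,2-diol F4.
- Tin-catalysed primary sulfonylation (TsCl, Et3N, Bu2SnO 2 mol%, CH2Cl2, 0 °C) gives (2S)-2-hydroxy-7-methyl-3-methylideneoct-6-en-1-yl 4-methylbenzenesulfonate F5.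
- Silylation (TBSOTf, 2,6-lutidine, CH2Cl2, −78 °C) gives (2S)-2-[(tert-butyldimethylsilyl)oxy]-7-methyl-3-methylideneoct-6-en-1-yl 4-methylbenzenesulfonate F6.
- Alkylation of the sodium enolate of 9 (NaH, DMF, NaI cat., 60 °C) gives ethyl (4R)-2-acetyl-4-[(tert-butyldimethylsilyl)oxy]-9-methyl-5-methylidenedec-8-enoate F7.
- Desilylation (HF·pyridine, THF, 0 → 25 °C) liberates 10, which lactonises, with a trace of Et3N if needed, and comes back to the route at 11.

**Further compounds**

F1 | step 8 | 4-hydroxy-3-[(2R)-2-hydroxy-7-methyl-3-methylideneoct-6-en-1-yl]-6-(2-oxo-2-phenylethyl)-2H-pyran-2-one | C=C(CCC=C(C)C)[C@H](O)Cc1c(O)cc(CC(=O)c2ccccc2)oc1=O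
F2 | step 7 | ethyl (2-phenyl-1,3-dioxolan-2-yl)acetate | CCOC(=O)CC1(c2ccccc2)OCCO1
F3 | step 7 | (5R)-5-(6-methylhepta-1,5-dien-2-yl)-3-[3-oxo-4-(2-phenyl-1,3-dioxolan-2-yl)butanoyl]oxolan-2-one | C=C(CCC=C(C)C)[C@H]1CC(C(=O)CC(=O)CC2(c3ccccc3)OCCO2)C(=O)O1
F4 | step 5 | (2S)-7-methyl-3-methylideneoct-6-ene-1,2-diol | C=C(CCC=C(C)C)[C@H](O)CO
F5 | step 5 | (2S)-2-hydroxy-7-methyl-3-methylideneoct-6-en-1-yl 4-methylbenzenesulfonate | C=C(CCC=C(C)C)[C@H](O)COS(=O)(=O)c1ccc(C)cc1
F6 | step 5 | (2S)-2-[(tert-butyldimethylsilyl)oxy]-7-methyl-3-methylideneoct-6-en-1-yl 4-methylbenzenesulfonate | C=C(CCC=C(C)C)[C@H](O[Si](C)(C)C(C)(C)C)COS(=O)(=O)c1ccc(C)cc1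
F7 | step 5 | ethyl (4R)-2-acetyl-4-[(tert-butyldimethylsilyl)oxy]-9-methyl-5-methylidenedec-8-enoate | C=C(CCC=C(C)C)[C@H](O[Si](C)(C)C(C)(C)C)CC(C(C)=O)C(=O)OCC
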